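| setting | ash | oak | flask |
|---|---|---|---|
| substrate | 0.10 M | 0.20 M | 0.10 M |
| gas phase | 4.5 mM (held) | 4.5 mM (held) | 4.5 mM (held) |
| remark | the very flask that is asked about, followed so far | run made earlier |  |
| time |  |  | 40 min |

| run | time / min | target / % | substrate / % |
|---|---|---|---|
| ash | 0.833 | 1.3 | 90.7 |
| ash | 2.50 | 3.1 | 74.9 |
| ash | 4.00 | 5.5 | 61.4 |
| ash | 6.00 | 8.2 | 48.4 |
| ash | 10.0 | 13.4 | 27.2 |
| ash | 12.0 | 15.8 | 20.3 |
| oak | 3.00 | 1.5 | 71.6 |
| oak | 5.00 | 3.5 | 57.2 |
| oak | 8.00 | 4.2 | 40.2 |
| oak | 15.0 | 8.9 | 16.4 |
| oak | 25.0 | 15.4 | 2.4 |
| oak | 40.0 | 15.3 | 0 |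

(each reading ± 0.5 percentage points)

- the analysis behind the earlier runs scatters by 0.5 percentage points, standard deviation
- at the start none of the gas phase is in solution

- summer: doubling the transfer coefficient of the gas phase, all else as stated
- dawn: doubling the saturation concentration of gas phase, all else as stated

1. the target standing at 40 min, as a percentage of the substrate charged
2. concentration of dissolved gas in solution at 4.0 min, in percent of saturation
3. the change that raises the amount of target at 40 min, in percent of the substrate charged most ("none" if none brings more than 2 percentage points) (summer / dawn / none)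
4. amount of target at 40 min, in percent of the substrate charged, after summer

- Slowness was where I began, since you wanted a quick number: target in the ash run reached 15.8% by 12.0 min, a mean supply N of 1.32 mM min⁻¹, while the oak run, charged with twice the substrate, showed a mean of 1.19 mM min⁻¹ by 15.0 min. So, since the oak mean read lower than the ash mean, I took gas transfer as the rate-limiting step while substrate lasted.
- Between 4.00 min and 10.0 min in the ash run, substrate fell faster than target rose, and I read that gap as a first-order loss with constant k of 0.104 min⁻¹.
- I then used the balance concentration ρ = N/k, 12.6 mM, the substrate level at which the loss runs as fast as gas capture.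
- I solved for substrate A with dA/dt = −kA − N from a charge c down to empty, holding the run gas-short up to the end where substrate is gone and target stops rising. My yield was (ρ/c)·ln(1 + c/ρ).
- For the oak run this gave 17.8% against a reading of 15.3%, so I carried the ratio f of 0.859.
- My ash figure was therefore 23.7%. Summer, doubling N and so ρ, gave me 34.7%. In this reckoning dawn doubled ρ as well, so ρ did not separate the two, and it gave me no figure for the dissolved gas.
- The forecast gave 24.5%, 12%, dawn and 33%, holding that “Doubling saturation doubles the rate at every substrate level”.
- The flask gave 22.7% of target and 1.67% of saturation at 4.0 min. The best change was summer, worth 8.7 percentage points against 6.4 points for dawn, and summer gave 31.4%.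

    gas phase ⇌ dissolved gas, rate k1*(csat - [dissolved gas]) (kL = 0.00520 s⁻¹)
    substrate + dissolved gas → target (k = 4.90 M⁻¹ s⁻¹)
    substrate → side product (k = 0.00170 s⁻¹)
    dissolved gas + target → over-reaction product (k = 0.0200 M⁻¹ s⁻¹)
    target ⇌ isomer of the product (K = 2.30, k = 6.50 × 10⁻⁵ s⁻¹)

- My ash figure stood 1 point above the flask. For the neighbouring flask charged with 0.17 M of substrate, the same ρ and f gave 17.0%. That flask held 17.1% of target at 40 min.

The runs were computed for substances that don't exist, and the scatter is random.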